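**Assumption:** the target SMILES is read as a 2,3-trans-3,4-trans tetrahydrofuran (ring carbons S, R, S and carbinol S, equivalent to 7'-hydroxylariciresinol numbering 7S,8R,8'S,7'S). Both aryl groups are 4-hydroxy-3-methoxyphenyl (Ar = 4-BnO-3-MeO-C6H3 when protected).

## Retrosynthetic overview
1. The target is unmasked from the THF 14 by debenzylation and desilylation. The THF ring comes from the trans-5-aryl-γ-lactone 11 by DIBAL and ionic hydrogenation, so the C7–O bond is already in place and C7 is never touched.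
2. The C7'/C8' pair is set by a proposed Ru-catalysed transfer-hydrogenation dynamic kinetic resolution (ATH–DKR) of the 3-aroyl lactone 10, itself made by lactone aldol and oxidation.
3. The lactone 8 comes from an Evans syn-aldol of a succinyl imide with benzylvanillin, which sets C7 and C8 and gives the trans-lactone.
4. Ring order: the γ-lactone forms first (Step 5), then the THF (Step 11).

## Route

**Step 1**
Reactants: 1 (S)-4-benzyloxazolidin-2-one; 2 mono-tert-butyl succinate
Product: 3 (S)-4-benzyl-3-[4-(tert-butoxy)-4-oxobutanoyl]oxazolidin-2-one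
Conditions: 2, PivCl, Et3N, THF, 0 °C; then 1, LiCl, rt
Reagents that add atoms: none
Why: Mixed-anhydride N-acylation (Evans imide formation) occurs only at the free acid, so the tBu ester is untouched.

**Step 2**
Reactants: 3; 4 4-(benzyloxy)-3-methoxybenzaldehyde
Product: 5 Evans syn-aldol adduct, tert-butyl (3S)-4-[(4S)-4-benzyl-2-oxooxazolidin-3-yl]-3-[(S)-(4-benzyloxy-3-methoxyphenyl)(hydroxy)methyl]-4-oxobutanoate
Conditions: Bu2BOTf, i-Pr2NEt, CH2Cl2, –78 → 0 °C; then 4, –78 °C → 0 °C; H2O2, pH 7 buffer/MeOH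
Reagents that add atoms: none (boron is removed in the workup)
Why: Evans syn-aldol via the Z-boron enolate; the (S)-benzyl auxiliary sets C8 and C7 with the configuration required by the target (C7 S, C8 R in target numbering).

**Step 3**
Reactants: 5
Product: 6 tert-butyl (3R)-3-[(S)-(4-benzyloxy-3-methoxyphenyl)(hydroxy)methyl]-4-hydroxybutanoate
Conditions: LiBH4, THF/H2O (100:1), 0 °C
Reagents that add atoms: none (only H is added)
Why: Reductive auxiliary removal (auxiliary recovered as 1); the hindered tBu ester survives and neither stereocentre is touched.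

**Step 4**
Reactants: 6
Product: 7 tert-butyl (3R)-4-(tert-butyldiphenylsilyloxy)-3-[(S)-aryl(hydroxy)methyl]butanoate
Conditions: TBDPSCl, imidazole, CH2Cl2, 0 °C
Reagents that add atoms: TBDPSCl, CC(C)(C)[Si](c1ccccc1)(c1ccccc1)Cl
Why: Silylation is selective for the primary over the hindered benzylic secondary alcohol, so C9 is permanently differentiated from C9'.

**Step 5**
Reactants: 7
Product: 8 (4R,5S)-5-(4-benzyloxy-3-methoxyphenyl)-4-[(TBDPSoxy)methyl]dihydrofuran-2(3H)-one (trans-lactone)
Conditions: TFA/CH2Cl2 (1:4), 0 °C, 2 h; concentrate; EDC·HCl, DMAP, CH2Cl2, 0 °C → rt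
Reagents that add atoms: none
Why: Acidolysis of the tBu ester followed by carbodiimide lactonisation; a syn-aldol gives the 4,5-trans γ-lactone, and the neutral EDC step avoids benzylic ionisation at C7.

**Step 6**
Reactants: 8; 4
Product: 9 aldol lactone (C8' trans to C8, carbinol C7' as an epimeric mixture)
Conditions: LiHMDS (1.1 equiv), THF, –78 °C; then 4, –78 °C; NH4Cl
Reagents that add atoms: none (the aldehyde 4 is a numbered reactant)
Why: Lactone enolate aldol at the most acidic CH2 (C8'), anti to the C8 substituent; the C7' configuration is irrelevant because it is oxidised next.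

**Step 7**
Reactants: 9
Product: 10 3-aroyl lactone (C8' epimerisable, largely enolised)
Conditions: Dess–Martin periodinane, NaHCO3, CH2Cl2, rt
Reagents that add atoms: none
Why: Oxidation of the benzylic carbinol to the ketone converges both C7' epimers onto one substrate.

**Step 8**
Reactants: 10
Product: 11 (3R,4R,5S)-3-[(S)-aryl(hydroxy)methyl]-4-[(TBDPSoxy)methyl]-5-aryl-lactone
Conditions: RuCl[(S,S)-TsDPEN](p-cymene) (2 mol%), HCO2H/Et3N (5:2), CH2Cl2, 40 °C, 36 h
Reagents that add atoms: none (HCO2H is only a hydride source; CO2 is lost)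
Why: Proposed new method: Noyori–Ikariya ATH–DKR, known for acyclic α-substituted β-keto esters, is applied to an enolisable, ring-locked 3-aroyl-γ-butyrolactone, where Et3N epimerises C8' through the enol while the (S,S)-Ru-hydride reduces the aryl ketone outer-sphere (CH/π-directed) to the (S)-carbinol; the trans-4-CH2OTBDPS group disfavours the cis-C8' epimer, so C7' (S) and C8' (trans to C9) are set together.

**Step 9**
Reactants: 11
Product: 12 C7'-OTBS lactone
Conditions: TBSOTf, 2,6-lutidine, CH2Cl2, –78 → 0 °C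
Reagents that add atoms: TBSOTf, CC(C)(C)[Si](C)(C)OS(=O)(=O)C(F)(F)F
Why: Silylation under weakly basic, low-temperature conditions avoids retro-aldol or elimination at the β-hydroxy lactone.

**Step 10**
Reactants: 12
Product: 13 lactol (C9' epimeric mixture)
Conditions: DIBAL-H (1.1 equiv), CH2Cl2, –78 °C; Rochelle salt workup
Reagents that add atoms: none (H only)
Why: Partial reduction of the single carbonyl to the lactol; the benzyl ethers and both silyl ethers are inert.

**Step 11**
Reactants: 13
Product: 14 (2S,3R,4S)-THF: 2-aryl-3-(TBDPSoxymethyl)-4-[(S)-aryl(OTBS)methyl]tetrahydrofuran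
Conditions: Et3SiH, BF3·OEt2, CH2Cl2, –78 → –30 °C
Reagents that add atoms: none (only H is delivered to the product)
Why: Ionic hydrogenation of the cyclic oxocarbenium converts C9' to CH2 without affecting C7, whose O–C bond is never broken.

**Step 12**
Reactants: 14
Product: 15 bis-phenol (OTBS, OTBDPS retained)
Conditions: H2 (1 atm), 10% Pd/C, EtOAc, rt, 2 h
Reagents that add atoms: none
Why: Hydrogenolysis of the two aryl benzyl ethers; the silyl ethers and the benzylic C–O bonds survive under short, neutral conditions.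

**Step 13**
Reactants: 15
Product: 16 target, 7'-hydroxylariciresinol stereoisomer
Conditions: TBAF, AcOH (buffer), THF, 0 °C → rt, 12 h
Reagents that add atoms: none
Why: Fluoride removes both silyl ethers; no stereocentre is affected.

## Compound list
1 | (S)-4-benzyloxazolidin-2-one | O=C1N[C@@H](Cc2ccccc2)CO1 | starting material
2 | 4-(tert-butoxy)-4-oxobutanoic acid | OC(=O)CCC(=O)OC(C)(C)C | starting material
3 | N-succinyl (tBu ester) Evans imide | O=C(CCC(=O)OC(C)(C)C)N1[C@@H](Cc2ccccc2)COC1=O | intermediate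
4 | 4-(benzyloxy)-3-methoxybenzaldehyde | COc1cc(C=O)ccc1OCc1ccccc1 | starting material
5 | Evans syn-aldol adduct | COc1cc([C@@H](O)[C@H](CC(=O)OC(C)(C)C)C(=O)N2[C@@H](Cc3ccccc3)COC2=O)ccc1OCc1ccccc1 | intermediate
6 | diol tBu ester | COc1cc([C@@H](O)[C@H](CC(=O)OC(C)(C)C)CO)ccc1OCc1ccccc1 | intermediate
7 | TBDPS ether | COc1cc([C@@H](O)[C@H](CC(=O)OC(C)(C)C)CO[Si](c2ccccc2)(c2ccccc2)C(C)(C)C)ccc1OCc1ccccc1 | intermediate
8 | trans-5-aryl-4-(TBDPSoxymethyl)-γ-lactone | CC(C)(C)[Si](c1ccccc1)(c1ccccc1)OC[C@H]1CC(=O)O[C@@H]1c1ccc(OCc2ccccc2)c(OC)c1 | intermediate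
9 | aldol lactone (C7' epimeric mixture; drawn without C7' stereo) | CC(C)(C)[Si](c1ccccc1)(c1ccccc1)OC[C@H]1[C@H](C(O)c2ccc(OCc3ccccc3)c(OC)c2)C(=O)O[C@@H]1c1ccc(OCc2ccccc2)c(OC)c1 | intermediate
10 | 3-aroyl lactone (C8' epimerisable; drawn without C8' stereo) | CC(C)(C)[Si](c1ccccc1)(c1ccccc1)OC[C@H]1C(C(=O)c2ccc(OCc3ccccc3)c(OC)c2)C(=O)O[C@@H]1c1ccc(OCc2ccccc2)c(OC)c1 | intermediate
11 | hydroxy lactone (C7' S, C8' trans) | CC(C)(C)[Si](c1ccccc1)(c1ccccc1)OC[C@H]1[C@H]([C@H](O)c2ccc(OCc3ccccc3)c(OC)c2)C(=O)O[C@@H]1c1ccc(OCc2ccccc2)c(OC)c1 | intermediate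
12 | C7'-OTBS lactone | CC(C)(C)[Si](c1ccccc1)(c1ccccc1)OC[C@H]1[C@H]([C@H](O[Si](C)(C)C(C)(C)C)c2ccc(OCc3ccccc3)c(OC)c2)C(=O)O[C@@H]1c1ccc(OCc2ccccc2)c(OC)c1 | intermediate
13 | lactol (C9' epimeric; drawn without C9' stereo) | CC(C)(C)[Si](c1ccccc1)(c1ccccc1)OC[C@H]1[C@H]([C@H](O[Si](C)(C)C(C)(C)C)c2ccc(OCc3ccccc3)c(OC)c2)C(O)O[C@@H]1c1ccc(OCc2ccccc2)c(OC)c1 | intermediate
14 | protected THF | CC(C)(C)[Si](c1ccccc1)(c1ccccc1)OC[C@H]1[C@H]([C@H](O[Si](C)(C)C(C)(C)C)c2ccc(OCc3ccccc3)c(OC)c2)CO[C@@H]1c1ccc(OCc2ccccc2)c(OC)c1 | intermediate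
15 | bis-phenol, silyl-protected | CC(C)(C)[Si](c1ccccc1)(c1ccccc1)OC[C@H]1[C@H]([C@H](O[Si](C)(C)C(C)(C)C)c2ccc(O)c(OC)c2)CO[C@@H]1c1ccc(O)c(OC)c1 | intermediate
16 | 4-{(S)-[(3S,4R,5S)-5-(4-hydroxy-3-methoxyphenyl)-4-(hydroxymethyl)oxolan-3-yl](hydroxy)methyl}-2-methoxyphenol | COc1cc([C@@H](O)[C@@H]2CO[C@H](c3ccc(O)c(OC)c3)[C@H]2CO)ccc1O | target

**Total steps:** 13. **Longest linear sequence:** 13 (Steps 1–13; aldehyde 4 is a commercial input used twice).

## Three steps most likely to fail
1. **Step 8 (proposed ATH–DKR).** The enolised aroyl lactone may react slowly, or the catalyst may choose the cis-C8' epimer. Fallback (known chemistry, different approach): skip the oxidation and the DKR. Use aldol 9 directly, since the E-lactone enolate is anti-selective and trans to C8, separate the (7'S) anti isomer by chromatography, and recycle the C7' epimer by DMP oxidation and (S)-Me-CBS reduction.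
2. **Step 11 (Et3SiH/BF3 on the lactol).** Benzylic C7–O or C7'–OTBS ionisation could erode stereochemistry or cause deoxygenation. Fallback: build the ring by SN2 instead. Reduce lactone 12 with LiAlH4 to the 1,4-diol (C7–OH and C9'–OH free, since C9 and C7' are silylated), tosylate the primary OH selectively (TsCl, pyridine), then close with NaH in THF. The C7 alkoxide is the nucleophile, so its configuration is retained.
3. **Step 12 (Pd/C hydrogenolysis).** Benzylic C–O hydrogenolysis at C7 or C7' could over-reduce the product. Fallback: remove the silyl groups first (TBAF), then debenzylate non-reductively with BCl3·SMe2, CH2Cl2, –20 °C.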